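(All constants are made up; the result is computed.)

The catalyst goes in as spent carrier, so ask how much of that start is left over at the moment you look.

    spent carrier + salt in the second phase ⇌ fresh carrier + spent salt in the second phase (K1 = 2.2, k1 = 2.9 /M/h)
    substrate ⇌ dormant form (K2 = 2.1, k2 = 0.10 /h)
    substrate + fresh carrier → target + spent carrier (k3 = 1.8 /M/h)

substrate 0.50 M; salt in the second phase 1.00 equiv; spent carrier 15 mol%; volume of the second phase over the first 2.0

- in the second phase: salt in the second phase, spent salt in the second phase; everything else is in the first
- charges count per volume of the first phase; a concentration in a rate is the amount of a species over the volume of its own phase; every rate counts per litre of the first phase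
- what has gone from substrate into another species counts as reacted, even if it can come back
- charge of substrate (flask): 0.50 M

- the form that holds most of the catalyst when 10% of the substrate are converted (spent carrier / fresh carrier)
- its share of the catalyst then

**Frozen rates.** Freeze substrate and salt at their charges; you look at 10% conversion. The salt, spread over the second phase, stands at 0.250 M. So each spent carrier turns fresh at 0.725 /h. Each fresh carrier meets substrate and turns spent at 0.900 /h. I also drop the return through spent salt, which this flask does not hold at the start.

**First way.** Balance the two rates. The spent share is the substrate rate over the sum of both, 55.4%.

**Second way.** Follow the approach from the start instead. The gap between the spent share and that balance shrinks by a factor e in the relaxation time of the carrier, one over the sum of the two rates: 0.615 h. The moment of 10% conversion comes at 0.84 h, which is 1.37 relaxation times in, fewer than two. So 25.4% of the gap survives, and the spent share is 66.7%.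

**Which cheats.** The two ways part, and the first one cheats. It describes a relaxed carrier, and at this moment my reckoning still leaves 25.4% of the gap. I commit to the second: spent carrier is the resting state, at 66.7%.

**The forecast.** The forecast names spent carrier at 68%, a point reached “before the carrier has fully relaxed”. My figure of 66.7% is slightly lower.

**The flask.** The simulation gives spent carrier at 67.3% at 10% conversion, with fresh carrier at 32.7%. Against the relaxation time of 0.615 h, that moment at 0.84 h is later, yet the spent share in this flask still stands 12 percentage points above the frozen balance of 55.4%, a distance equal to 26.7% of the starting gap.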